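(The numbers in the tables are calculated with constants of no real substance; noise was put on by code.)

Target after 12 min is what you asked me for, across three loadings of free catalyst, and the forecast below stands beside my own reckoning. I treated the flask as two stages: solid substrate enters solution, and the dissolved part becomes target.

common to all: solid substrate 0.050 M
- south-east: protic impurity 2.5 mM; free catalyst 0.51 mol%; run made earlier
- south: protic impurity 2.5 mM; free catalyst 2.1 mol%; run made earlier
- ochre: protic impurity 2.50 mM; free catalyst 0.6 mol%; time 12 min
- blue: protic impurity 2.50 mM; free catalyst 1.2 mol%; time 12 min
- amber: protic impurity 2.50 mM; free catalyst 2.5 mol%; time 12 min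

| run | time / min | target / % | solid substrate / % |
|---|---|---|---|
| south-east | 0.417 | 0 | 98.5 |
| south-east | 1.33 | 1.5 | 95.1 |
| south-east | 2.50 | 2.4 | 90.9 |
| south-east | 4.00 | 3.7 | 86.2 |
| south-east | 5.00 | 6.8 | 85.6 |
| south-east | 6.00 | 8.6 | 80.2 |
| south-east | 8.00 | 12.2 | 74.6 |
| south | 1.33 | 3.4 | 95.4 |
| south | 2.50 | 5.3 | 91.0 |
| south | 4.00 | 10.8 | 85.3 |
| south | 5.00 | 13.6 | 82.0 |
| south | 6.00 | 17.6 | 78.4 |
| south | 8.00 | 25.6 | 71.4 |

(standard deviation of a reading: 0.5 percentage points)

- amount of target at the end, in percent of the solid substrate charged for ochre, blue, amber, in this order
- how that number moves from the first to the last of them (hardly changes / rises all the way / rises, then falls / falls all the way / falls, then rises)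

- solid, in amounts per volume of the solution: solid substrate
- at the start none of the solid substrate is in solution
- "hardly changes" means that all values lie within two and a half points (for a concentration: within two and a half percent of the largest)

Whatever was neither target nor solid substrate I called the pool. Over the last two readings of the south-east run it averaged 12.2 %. Multiplying by ln(2) and dividing by the rate at which target appeared gave 4.70 min. That is the pool half-life, a pseudo-first-order reading of how long dissolved material waited. In the south run the pool averaged 3.50 %, and the half-life was 0.607 min.

I took the lifetime of the south run, 0.875 min, for amber, and it is far shorter than the run, so target there simply lags the dissolving. For ochre I scaled the south-east lifetime by loading: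

feed, south: 0.0360 /min of the charge; south-east: 0.0307 /min

amber: feed × (t − lifetime) = 40.0 %

ochre: lifetime 5.76 min, target 21.4 %

The forecast gave 25 %, 34 % and 40 %, rises all the way, holding that “the row rises but saturates as dissolution becomes limiting”. My ochre figure stood lower.

The flasks gave 22.9 %, 33.9 % and 40.2 %: rises all the way.

    2 starting material → self-condensation product (k = 2.21 /M/min)
    catalyst intermediate B → free catalyst + target (k = 28.4 /min)
    solid substrate ⇌ starting material, rate k3*(cs3 - [starting material]) while solid is left; crystals form when [starting material] > cs3 (solubility = 17.0 mM, k = 0.111 /min)
    starting material + protic impurity → quenched substrate (k = 18.5 /M/min)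
    catalyst intermediate A ⇌ catalyst intermediate B (K = 1.50, k = 8.78 /min)
    starting material + free catalyst → catalyst intermediate A (k = 2340 /M/min)

Reckoned the same way between 6.00 min and 12.0 min, the pool half-life was 3.64 min in ochre and 0.557 min in amber, so 3.30 and 21.5 half-lives fitted into the run. In ochre at 5.62 min, free catalyst had a half-life of 0.080 min against capture by starting material, while catalyst intermediate B had one of 1.5 s, and at 12.0 min the resting state of ochre was catalyst intermediate A, holding 51.5 % of the catalyst.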